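**Plan**

- Retrosynthesis: remove the four benzyl ethers, then cut in each half the O1–C8a aryl ether and the C4–C4a bond. This detaches both phloroglucinol rings A and leaves the C2–C3–C3''–C2'' core with C4/C4'' as lactone carbonyls. Last, cut C3–C3'' and the two lactone C–O bonds to reach two molecules of 4-methoxycinnamic acid.
- Enabling feature: the central C3–C3'' bond connects the alpha-carbons of the C4 and C4'' ketones, and beside each lies a benzylic carbon (C2, C2'') that bears a ring oxygen and the electron-rich 4-methoxyphenyl ring B. This is the imprint of a tail-to-tail radical-cation union of two anisylacrylic acids in which each benzylic cation is caught by a carboxyl group.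
- Forward order: the anodic dimerisation closes both gamma-lactone rings at once. After resolution the lactones are reduced to lactols and ring A is added to C4 and C4'' as a 2-fluoroaryl Grignard reagent. Both pyran rings C then close by SNAr of the C2 and C2'' oxygens (the former lactone ring oxygens, now O1 and O1''), the C4 carbinols are oxidised to ketones, and the benzyl groups are removed.
- Stereochemistry: the cis-fused, exo,exo dilactone fixes the relative configuration of C2, C3, C3'' and C2''; it maps onto 2,3-cis, 2'',3''-cis with homochiral C3/C3''. The absolute configuration comes from chromatographic resolution of the racemic dilactone. Every later bond is made at oxygen or at C4, and no strong base ever meets a C4 ketone, so the four centres are not touched.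

Key step: step 1

Assumption: flavonoid numbering is used for the target and its open-chain precursors (O1, C2, C3, C4, doubly primed locants for the second half; ring A = phloroglucinol ring, ring B = 4-methoxyphenyl, ring C = pyranone). The enantiomers of the racemic dilactone are taken to be separable on a polysaccharide phase, and the (1S,2S,5S,6S) antipode is to be identified by anomalous-dispersion crystallography or ECD before it is carried on.

**Route**

Step 1
Reactants: 1 (E)-4-methoxycinnamic acid (two molecules)
Product: 2 rac-(1S,2S,5S,6S)-2,6-bis(4-methoxyphenyl)-3,7-dioxabicyclo[3.3.0]octane-4,8-dione (cis-fused, both aryl groups exo)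
Conditions: undivided cell, graphite anode, Pt cathode, constant current (5 mA cm−2, ca. 1.1 F per mol of 1), Bu4NBF4 (0.1 M), (CF3)2CHOH/CH2Cl2 1:1, 0 °C; stopped before full conversion
Reagents that add atoms: none
Why: Proposed new method: anodic one-electron oxidation of the anisyl-conjugated alkene of 1 (the acid is not ionised, so no carboxylate is available for Kolbe oxidation) should give a radical cation with spin at the carbon alpha to carboxyl, and tail-to-tail union of two such species (or of a radical cation with neutral 1 followed by a second electron transfer) forms the C3–C3'' bond and leaves two 4-methoxybenzylic cations, the closest known reactions being the dimerisation of 4-alkoxycinnamic acids to these dilactones with Tl(OCOCF3)3 or CoF3 and the anodic dimerisation of 4-methoxystyrenes. Each cation should be captured by the carboxyl group of the other half in a 5-exo-trig closure, since its own carboxyl could only form a four-membered ring, so both gamma-lactone rings and both C–O bonds arise in the same operation. The two ring-fusion centres can only be cis in a bicyclo[3.3.0]octane, so only the homochiral coupling product can lactonise twice, and each aryl group is expected to take the exo (convex) position, a preference that reversible ionisation of the 4-methoxybenzylic C–O bond in the acidic medium allows to be reached. The step needs selectivity for oxidation of 1 over product 2, which the lower oxidation potential of the conjugated anisyl alkene relative to the isolated anisyl rings of 2 should secure at low current density and partial conversion, while the fluorinated alcohol stabilises the radical cation and is too weak a nucleophile to compete with the internal carboxyl groups. The electrode exerts no absolute control, so 2 is racemic.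

Step 2
Reactants: 2 rac-dilactone
Product: 3 (1S,2S,5S,6S)-2,6-bis(4-methoxyphenyl)-3,7-dioxabicyclo[3.3.0]octane-4,8-dione (single enantiomer)
Conditions: preparative SFC, amylose tris(3,5-dimethylphenylcarbamate) on silica, CO2/MeOH, 35 °C
Reagents that add atoms: none
Why: Chromatographic resolution on a polysaccharide chiral stationary phase, which should discriminate well between the antipodes of a rigid, C2-symmetric bis-aryl dilactone; no stereocentre is formed or touched, the wanted antipode is simply selected.

Step 3
Reactants: 3 (1S,2S,5S,6S)-dilactone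
Product: 4 (1S,2S,5S,6S)-2,6-bis(4-methoxyphenyl)-3,7-dioxabicyclo[3.3.0]octane-4,8-diol (bis-lactol, anomer mixture)
Conditions: iBu2AlH (2.4 equiv), CH2Cl2/THF, −78 °C; aq. KNaC4H4O6 (potassium sodium tartrate)
Reagents that add atoms: none
Why: Partial reduction of a gamma-lactone to the lactol with iBu2AlH, whose tetrahedral aluminium alkoxide persists at −78 °C until work-up; the two anomeric centres form without control (they are consumed in step 6) and the cis-fused bicyclic lactol form protects C3/C3'' from epimerisation.

Step 4
Reactants: 5 5-fluorobenzene-1,3-diol; 6 benzyl bromide (two molecules)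
Product: 7 1,3-bis(benzyloxy)-5-fluorobenzene
Conditions: 6 (2.2 equiv), K2CO3 (3 equiv), DMF, 60 °C
Reagents that add atoms: none
Why: Twofold Williamson ether synthesis in which each of the two phenoxides of 5 displaces bromide from one molecule of the reactive benzylic halide 6.

Step 5
Reactants: 7 1,3-bis(benzyloxy)-5-fluorobenzene
Product: 8 1,5-bis(benzyloxy)-3-fluoro-2-iodobenzene
Conditions: N-iodosuccinimide (1.05 equiv), CF3CO2H (cat.), MeCN, 0 °C → rt
Reagents that add atoms: N-iodosuccinimide, O=C1CCC(=O)N1I
Why: Electrophilic aromatic iodination, expected at the position para to one benzyloxy group and ortho to the other (next to fluorine) and not at the more hindered carbon between the two benzyloxy groups, as is usual for 5-substituted 1,3-dialkoxybenzenes.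

Step 6
Reactants: 4 bis-lactol; 8 1,5-bis(benzyloxy)-3-fluoro-2-iodobenzene (two molecules)
Product: 10 tetraol (1S,2S,3S,4S)-2,3-bis{[2,4-bis(benzyloxy)-6-fluorophenyl](hydroxy)methyl}-1,4-bis(4-methoxyphenyl)butane-1,4-diol (epimer mixture at the two new carbinol centres C4/C4''), via arylmagnesium chloride 9 (not isolated)
Conditions: 8 (5 equiv), iPrMgCl·LiCl (5 equiv), THF, −20 °C; then 4, −20 → 0 °C; aq. NH4Cl
Reagents that add atoms: isopropylmagnesium chloride–lithium chloride, CC(C)[Mg]Cl.[Li+].[Cl-] (supplies Mg and Cl of intermediate 9 only)
Why: Iodine–magnesium exchange followed by Grignard addition of one molecule of 9 to each aldehyde tautomer of the magnesium lactolates (the excess reagent first deprotonates the lactol hydroxyls, and the arene 7 so formed is recovered); C2, C3, C3'' and C2'' are not involved, and the new C4/C4'' carbinol centres form without control, which is of no consequence because they are oxidised in step 8.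

Step 7
Reactants: 10 tetraol
Product: 11 (2S,3R,2''S,3''R)-5,7,5'',7''-tetrakis(benzyloxy)-4',4'''-dimethoxy-3,3''-biflavan-4,4''-diol (2,3-cis and 2'',3''-cis; C4/C4'' epimer mixture; the spatial arrangement at C3/C3'' is that of the target, the descriptor differs only because C2 now outranks C4)
Conditions: KOtBu (5 equiv), DMF, 0 → 60 °C, argon
Reagents that add atoms: none
Why: Double intramolecular SNAr in which the C2 and C2'' potassium alkoxides displace fluoride with six-membered ring closure (the alternatives would be seven-membered), a closure known for 3,5-dialkoxyfluoroarenes in flavan synthesis; the O–aryl bond is formed with retention at C2, and without a carbonyl group neither retro-aldol cleavage nor enolisation at C3 can occur.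

Step 8
Reactants: 11 biflavan-4,4''-diol
Product: 12 (2S,3S,2''S,3''S)-5,7,5'',7''-tetrakis(benzyloxy)-4',4'''-dimethoxy-3,3''-biflavanone (2,3-cis, 2'',3''-cis)
Conditions: Dess–Martin periodinane (3 equiv), NaHCO3, CH2Cl2, 0 °C → rt; aq. Na2S2O3/NaHCO3
Reagents that add atoms: none
Why: Dess–Martin oxidation of the two benzylic secondary alcohols under buffered, essentially neutral conditions, which should leave the kinetically held cis configuration at C3/C3'' and the acid-sensitive benzylic ethers intact and converge both C4 epimers on one diketone.

Step 9
Reactants: 12 tetra-O-benzyl biflavanone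
Product: 13 (2S,3S,2''S,3''S)-5,7,5'',7''-tetrahydroxy-4',4'''-dimethoxy-3,3''-biflavanone (target)
Conditions: H2 (1 atm), 10% Pd/C, EtOAc/THF, rt
Reagents that add atoms: none
Why: Catalytic hydrogenolysis of the four benzyl aryl ethers under neutral conditions, which spare the methyl ethers, the hydrogen-bonded C4 ketones and the C2–O1 bonds and give no occasion for epimerisation.

**Compound list**

1 | (E)-4-methoxycinnamic acid | COc1ccc(/C=C/C(=O)O)cc1 | starting material
2 | rac-(1S,2S,5S,6S)-2,6-bis(4-methoxyphenyl)-3,7-dioxabicyclo[3.3.0]octane-4,8-dione (racemate; relative configuration shown) | O=C1O[C@H](c3ccc(OC)cc3)[C@@H]2[C@H]1[C@@H](c3ccc(OC)cc3)OC2=O | intermediate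
3 | (1S,2S,5S,6S)-2,6-bis(4-methoxyphenyl)-3,7-dioxabicyclo[3.3.0]octane-4,8-dione (single enantiomer) | O=C1O[C@H](c3ccc(OC)cc3)[C@@H]2[C@H]1[C@@H](c3ccc(OC)cc3)OC2=O | intermediate
4 | (1S,2S,5S,6S)-2,6-bis(4-methoxyphenyl)-3,7-dioxabicyclo[3.3.0]octane-4,8-diol (anomer mixture) | OC1O[C@H](c3ccc(OC)cc3)[C@@H]2[C@H]1[C@@H](c3ccc(OC)cc3)OC2O | intermediate
5 | 5-fluorobenzene-1,3-diol | Oc1cc(O)cc(F)c1 | starting material
6 | benzyl bromide | BrCc1ccccc1 | starting material
7 | 1,3-bis(benzyloxy)-5-fluorobenzene | Fc1cc(OCc2ccccc2)cc(OCc2ccccc2)c1 | intermediate
8 | 1,5-bis(benzyloxy)-3-fluoro-2-iodobenzene | Fc1cc(OCc2ccccc2)cc(OCc2ccccc2)c1I | intermediate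
9 | [2,4-bis(benzyloxy)-6-fluorophenyl]magnesium chloride (LiCl complex, not isolated) | Fc1cc(OCc2ccccc2)cc(OCc2ccccc2)c1[Mg]Cl | intermediate
10 | (1S,2S,3S,4S)-2,3-bis{[2,4-bis(benzyloxy)-6-fluorophenyl](hydroxy)methyl}-1,4-bis(4-methoxyphenyl)butane-1,4-diol (epimer mixture at the two side-arm carbinols) | COc1ccc([C@@H](O)[C@@H](C(O)c2c(F)cc(OCc3ccccc3)cc2OCc2ccccc2)[C@H](C(O)c2c(F)cc(OCc3ccccc3)cc2OCc2ccccc2)[C@H](O)c2ccc(OC)cc2)cc1 | intermediate
11 | (2S,3R,2''S,3''R)-5,7,5'',7''-tetrakis(benzyloxy)-4',4'''-dimethoxy-3,3''-biflavan-4,4''-diol (C4/C4'' epimer mixture) | COc1ccc([C@H]2Oc3cc(OCc4ccccc4)cc(OCc4ccccc4)c3C(O)[C@H]2[C@@H]2C(O)c3c(OCc4ccccc4)cc(OCc4ccccc4)cc3O[C@@H]2c2ccc(OC)cc2)cc1 | intermediate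
12 | (2S,3S,2''S,3''S)-5,7,5'',7''-tetrakis(benzyloxy)-4',4'''-dimethoxy-3,3''-biflavanone | COc1ccc([C@H]2Oc3cc(OCc4ccccc4)cc(OCc4ccccc4)c3C(=O)[C@H]2[C@@H]2C(=O)c3c(OCc4ccccc4)cc(OCc4ccccc4)cc3O[C@@H]2c2ccc(OC)cc2)cc1 | intermediate
13 | (2S,3S,2''S,3''S)-5,7,5'',7''-tetrahydroxy-4',4'''-dimethoxy-3,3''-biflavanone | COc1ccc([C@H]2Oc3cc(O)cc(O)c3C(=O)[C@H]2[C@@H]2C(=O)c3c(O)cc(O)cc3O[C@@H]2c2ccc(OC)cc2)cc1 | target

**Step count and risks**

Total: 9 steps. Longest linear sequence: 7 steps (steps 1, 2, 3, 6, 7, 8, 9, from 1 to 13); the aryl branch (steps 4 and 5) joins at step 6.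

Step 1 (key step, proposed method). The electrolysis may fail through filming of the anode by oligomers, through further oxidation of the anisyl rings of the product, or through diversion of the dimeric cation to cyclobutane, tetralin or solvent-capture products instead of double lactonisation. Fallback, from 1 to 2: the electrode is given up for a stoichiometric metal oxidant in strongly acidic solution, Tl(OCOCF3)3 with BF3·OEt2 in CF3CO2H/CH2Cl2 at low temperature. This is the documented dimerisation of 4-alkoxycinnamic acids by trivalent thallium, in which the radical cation is generated by the metal and the acid equilibrates the aryl groups to the exo positions. It gives the same racemic dilactone 2 without any new intermediate, and the route continues with step 2.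

Step 7. Displacement of fluoride from a ring that carries no activating group may be sluggish, and forcing conditions may bring attack of the C4 alkoxides on the fluoroarene of the other half (seven-membered closure) or decomposition of the tetra-alkoxide. Fallback, from 3 to 12: the ring closure is moved to the ketone oxidation level, where the ortho carbonyl activates the fluoroarene. Dilactone 3 is opened with Me(MeO)NH·HCl/AlMe3 to the bis(N-methoxy-N-methylamide) diol F3. Its two benzylic hydroxyls are silylated (TBSOTf, 2,6-lutidine) to give the bis(silyl ether) F4. Grignard reagent 9 (THF, −20 → 0 °C) converts both amides into the bis(2-fluoroaryl ketone) F5. Bu4NF in THF at 0 °C then unveils the C2/C2'' alkoxides, which close both pyranone rings at once by carbonyl-activated SNAr and give 12 directly. The silyl groups keep the alkoxides masked (no hemiketal, no retro-aldol) until the moment of closure. Steps 3, 6, 7 and 8 are bypassed.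

Step 6. The magnesium lactolates may open too slowly at the temperature the 2-fluoroaryl Grignard reagent tolerates, warming may cost the reagent by loss of MgClF to an aryne, and the reaction may stall after the first addition. Fallback, from 3 to 10: the aldehyde-level electrophile is abandoned. Iodide 8 undergoes iodine–lithium exchange (nBuLi, THF, −78 °C) to the aryllithium F1, which is stable at that temperature. F1 adds once to each lactone carbonyl of 3, since the di-ortho-substituted ketone (held as hemiketal) resists a second addition, and gives the diketo diol F2. LiBH4 in THF then reduces both carbonyl groups to tetraol 10. Step 3 is bypassed.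

Further compounds
F0 | step 1 | none | none
F1 | step 6 | [2,4-bis(benzyloxy)-6-fluorophenyl]lithium | [Li]c1c(F)cc(OCc2ccccc2)cc1OCc1ccccc1
F2 | step 6 | (2S,3S)-1,4-bis[2,4-bis(benzyloxy)-6-fluorophenyl]-2,3-bis[(S)-hydroxy(4-methoxyphenyl)methyl]butane-1,4-dione (in equilibrium with its bis-hemiketal) | COc1ccc([C@@H](O)[C@@H](C(=O)c2c(F)cc(OCc3ccccc3)cc2OCc2ccccc2)[C@H](C(=O)c2c(F)cc(OCc3ccccc3)cc2OCc2ccccc2)[C@H](O)c2ccc(OC)cc2)cc1
F3 | step 7 | (2S,3S)-2,3-bis[(S)-hydroxy(4-methoxyphenyl)methyl]-N1,N4-dimethoxy-N1,N4-dimethylbutanediamide | COc1ccc([C@@H](O)[C@@H](C(=O)N(C)OC)[C@H](C(=O)N(C)OC)[C@H](O)c2ccc(OC)cc2)cc1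
F4 | step 7 | (2S,3S)-2,3-bis[(S)-(tert-butyldimethylsilyloxy)(4-methoxyphenyl)methyl]-N1,N4-dimethoxy-N1,N4-dimethylbutanediamide | COc1ccc([C@@H](O[Si](C)(C)C(C)(C)C)[C@@H](C(=O)N(C)OC)[C@H](C(=O)N(C)OC)[C@H](O[Si](C)(C)C(C)(C)C)c2ccc(OC)cc2)cc1
F5 | step 7 | (2S,3S)-1,4-bis[2,4-bis(benzyloxy)-6-fluorophenyl]-2,3-bis[(S)-(tert-butyldimethylsilyloxy)(4-methoxyphenyl)methyl]butane-1,4-dione | COc1ccc([C@@H](O[Si](C)(C)C(C)(C)C)[C@@H](C(=O)c2c(F)cc(OCc3ccccc3)cc2OCc2ccccc2)[C@H](C(=O)c2c(F)cc(OCc3ccccc3)cc2OCc2ccccc2)[C@H](O[Si](C)(C)C(C)(C)C)c2ccc(OC)cc2)cc1
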